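**Plan**

1. Retrosynthesis: the senecioate C9–O bond is cut first. Next come C7–C8 and the C9–H bond together (aldol–Tishchenko), which opens the seven-membered ring to a keto aldehyde. Then C5–C6 is cut (ester-enolate aldol through a temporary O9–C7 lactone tether, the C5 oxygen being removed afterwards), then C4–C5 and C10–C11 (vinylketene [2+2]), and last C1–C2 (vinylogous aldol).
2. Forward: (S)-but-3-yn-2-ol → E-enal → acyclic dienoic acid → bicyclo[3.1.1]heptanone (cyclobutane C4–C5–C11–C10) → bridged lactone that fixes C5 → enone keto aldehyde → seven-membered ring → mixed diester.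
3. Enabling feature: O7 and O9 sit trans on C7 and C9 across the C8 methylene of the seven-membered ring C4–C5–C6–C7–C8–C9–C10 and carry different acyl groups. The quaternary C6 and C10 leave C8 as the only enolisable carbon beside C9 and make the C7 aldehyde non-enolisable, and the two arms are held cofacial on the one-carbon bridges C5 and C10.
4. Stereochemistry: the alkynol centre is carried as C9 (a relay, oxidised before the key step). C1 (S), from a catalyst-controlled vinylogous Mukaiyama aldol, steers the [2+2] (C4, C10, C11) and is later oxidised. The lactone tether plus an endo-face radical reduction fix C5. A chiral lanthanide selects C7, and the Tishchenko hydride transfer copies C7 to C9.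
5. Convention: carbons are numbered as in the target (C1 ketone, C2=C3, cyclobutane C4–C5–C11–C10, C6 gem-dimethyl, C7, C8, C9, C10 methyl). On C5 and C10, "exo" points toward the other one-carbon bridge and "endo" points over the C1–C2–C3 bridge.

Key step: step 17

Assumption: the (S,S) antipode of the bisphosphoramide (step 5) is taken to be the one that gives C1 (S); its sense is to be confirmed on a first run and the mirror-image catalyst used if it proves opposite. Step 17 is written for the binaphthoxide enantiomer that gives C7 (R), to be identified on a first run.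

**Route**

Step 1
Reactants: 1 (S)-but-3-yn-2-ol
Product: 2 (S)-1-[(but-3-yn-2-yloxy)methyl]-4-methoxybenzene
Conditions: NaH, 4-methoxybenzyl chloride, tetrabutylammonium iodide (cat.), THF/DMF, 0 °C → rt
Reagents that add atoms: 4-methoxybenzyl chloride, COc1ccc(CCl)cc1
Why: Williamson etherification of the sodium alkoxide with the benzylic chloride should protect O9 without touching the carbinol centre, which is carried on as C9.

Step 2
Reactants: 2 (S)-1-[(but-3-yn-2-yloxy)methyl]-4-methoxybenzene
Product: 4 (2E,4S)-4-[(4-methoxybenzyl)oxy]-3-methylpent-2-en-1-ol, via alkenyldimethylalane 3 (not isolated)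
Conditions: Me3Al, Cp2ZrCl2 (cat.), CH2Cl2, 0 °C → rt; then n-BuLi, (CH2O)n, THF, −78 °C → rt; aq. HCl
Reagents that add atoms: trimethylaluminium, C[Al](C)C; formaldehyde (as paraformaldehyde), C=O
Why: Zirconium-catalysed carboalumination of the terminal alkyne adds methyl (to the future C10) and aluminium (to the future C4) to the same side, and the derived alanate is hydroxymethylated with retention, so the E geometry (C9 trans to C1) follows from syn carbometalation.

Step 3
Reactants: 4 (2E,4S)-4-[(4-methoxybenzyl)oxy]-3-methylpent-2-en-1-ol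
Product: 5 (2E,4S)-4-[(4-methoxybenzyl)oxy]-3-methylpent-2-enal
Conditions: activated MnO2, CH2Cl2, rt
Reagents that add atoms: none
Why: Oxidation with activated MnO2 is selective for allylic alcohols and should give the E enal without isomerisation or attack on the PMB ether.

Step 4
Reactants: 6 methyl 3-methylbut-2-enoate
Product: 7 (Z)-tert-butyl[(1-methoxy-3-methylbuta-1,3-dien-1-yl)oxy]dimethylsilane
Conditions: LDA, THF, −78 °C; DMPU, TBSCl, −78 °C → rt
Reagents that add atoms: tert-butyldimethylsilyl chloride, CC(C)(C)[Si](C)(C)Cl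
Why: γ-Deprotonation of the enoate with LDA and O-silylation of the extended enolate (silyl dienol ether formation) gives the vinylogous ketene acetal needed as nucleophile.

Step 5
Reactants: 5 (2E,4S)-4-[(4-methoxybenzyl)oxy]-3-methylpent-2-enal; 7 (Z)-tert-butyl[(1-methoxy-3-methylbuta-1,3-dien-1-yl)oxy]dimethylsilane
Product: 8 methyl (2E,5S,6E,8S)-5-hydroxy-8-[(4-methoxybenzyl)oxy]-3,7-dimethylnona-2,6-dienoate
Conditions: SiCl4, (S,S)-bisphosphoramide (two N,N'-dimethyl-1,1'-binaphthyl-2,2'-diamine phosphoramides joined by a pentane-1,5-diylbis(methylamino) linker, 5 mol%), i-Pr2NEt (cat.), CH2Cl2, −78 °C; aq. NaHCO3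
Reagents that add atoms: none
Why: Vinylogous Mukaiyama aldol addition under Lewis-base-activated SiCl4, in which the chiral phosphoramide-bound silyl cation activates the enal and the dienol ether attacks through its γ-carbon by 1,2-addition in an open transition state on the Si face of the aldehyde, should set the carbinol (C5 of the chain, the future C1) as S by catalyst control, the E enoate arising from the s-trans diene.

Step 6
Reactants: 8 methyl (2E,5S,6E,8S)-5-hydroxy-8-[(4-methoxybenzyl)oxy]-3,7-dimethylnona-2,6-dienoate
Product: 9 methyl (2E,5S,6E,8S)-5-[(tert-butyldimethylsilyl)oxy]-8-[(4-methoxybenzyl)oxy]-3,7-dimethylnona-2,6-dienoate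
Conditions: TBSOTf, 2,6-lutidine, CH2Cl2, −78 → 0 °C
Reagents that add atoms: tert-butyldimethylsilyl triflate, CC(C)(C)[Si](C)(C)OS(=O)(=O)C(F)(F)F
Why: Silylation of the secondary allylic alcohol with the silyl triflate and a hindered pyridine base (silyl ether formation) should be fast at low temperature and avoids ionisation of the allylic carbinol.

Step 7
Reactants: 9 methyl (2E,5S,6E,8S)-5-[(tert-butyldimethylsilyl)oxy]-8-[(4-methoxybenzyl)oxy]-3,7-dimethylnona-2,6-dienoate
Product: 10 (2E,5S,6E,8S)-5-[(tert-butyldimethylsilyl)oxy]-8-[(4-methoxybenzyl)oxy]-3,7-dimethylnona-2,6-dienoic acid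
Conditions: LiOH, THF/MeOH/H2O, 45 °C; then aq. HCl to pH 4, 0 °C
Reagents that add atoms: lithium hydroxide, [Li+].[OH-]
Why: Saponification of the methyl ester followed by mild acidification should give the acid without loss of the secondary silyl ether or migration of the double bonds.

Step 8
Reactants: 10 (2E,5S,6E,8S)-5-[(tert-butyldimethylsilyl)oxy]-8-[(4-methoxybenzyl)oxy]-3,7-dimethylnona-2,6-dienoic acid
Product: 13 (4S)-4-[(tert-butyldimethylsilyl)oxy]-7-[(1S)-1-[(4-methoxybenzyl)oxy]ethyl]-7-methyl-2-methylidenebicyclo[3.1.1]heptan-6-one (target numbering: C5 ketone; C3 methylidene; C1 OTBS on the side of the C5 bridge; C10 methyl endo and C9 arm exo), via acid chloride 11 (not isolated), via vinylketene 12 (not isolated)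
Conditions: 1-chloro-N,N,2-trimethylprop-1-en-1-amine, CH2Cl2, 0 °C → rt; then slow addition to Et3N, toluene, reflux, high dilution
Reagents that add atoms: none
Why: Intramolecular [2+2] cycloaddition of a vinylketene to a trisubstituted alkene, in which γ-dehydrochlorination through the C3 methyl gives the vinylketene, its carbonyl carbon (C5) bonds to the less substituted C4 and its α-carbon (C11) to C10, suprafacial addition to the E alkene places the C9 arm exo and the methyl endo, and allylic 1,3-strain at C1 (hydrogen toward the Z methyl on C10, silyloxy away from it) selects the alkene face and thereby C4, C10 and C11.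

Step 9
Reactants: 13 bicyclic ketone with C9 PMB ether
Product: 14 (4S)-4-[(tert-butyldimethylsilyl)oxy]-7-[(1S)-1-hydroxyethyl]-7-methyl-2-methylidenebicyclo[3.1.1]heptan-6-one (ring stereochemistry as in 13)
Conditions: DDQ, CH2Cl2/pH 7 buffer, 0 °C → rt
Reagents that add atoms: none
Why: DDQ oxidises the electron-rich 4-methoxybenzyl ether to an oxocarbenium ion that water cleaves (oxidative PMB removal), while the silyl ether, the 1,1-disubstituted alkene and the cyclobutanone should be inert.

Step 10
Reactants: 14 C9 alcohol; 15 2-methylpropanoyl chloride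
Product: 16 (1S)-1-[(4S)-4-[(tert-butyldimethylsilyl)oxy]-7-methyl-2-methylidene-6-oxobicyclo[3.1.1]heptan-7-yl]ethyl 2-methylpropanoate (ring stereochemistry as in 13)
Conditions: pyridine, DMAP, CH2Cl2, 0 °C → rt
Reagents that add atoms: none
Why: DMAP-catalysed acylation (esterification with an acid chloride) of the hindered secondary alcohol installs the isobutyrate whose α-carbon and carbonyl carbon become C6 and C7 and whose ester oxygen serves as the tether.

Step 11
Reactants: 16 C9 isobutyrate of the bicyclic ketone
Product: 18 bridged lactone methyl oxalate (C6–C7(=O)–O9 lactone spanning exo-C5 and exo-C10; C5 endo O–C(=O)CO2Me; C9 S with its methyl C8; C1 OTBS; C3 methylidene), via lithium aldolate 17 (not isolated)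
Conditions: LDA, THF, −78 → −40 °C; then ClC(=O)CO2Me, −78 → 0 °C
Reagents that add atoms: methyl chlorooxalate, COC(=O)C(=O)Cl
Why: Intramolecular aldol addition of the ester lithium enolate to the non-enolisable C5 cyclobutanone (7-(enolendo)-exo-trig), in which the enolate hangs from O9 on the exo arm of C10 and can reach C5 only on its exo face, should place C6 exo and O5 endo, the strained-ketone adduct being trapped at once as the methyl oxalate.

Step 12
Reactants: 18 bridged lactone methyl oxalate
Product: 19 C5-deoxy bridged lactone (C5–H endo, C6 exo; C1 OTBS; C3 methylidene)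
Conditions: Bu3SnH, AIBN (cat.), toluene, reflux
Reagents that add atoms: none
Why: Barton–McCombie-type radical deoxygenation, in which the stannyl radical fragments the tertiary methyl oxalate to the C5 cyclobutyl radical that is locked in the lactone bridge and can take hydrogen from Bu3SnH only on its endo face, should give C5 the configuration of the target.

Step 13
Reactants: 19 C5-deoxy bridged lactone
Product: 20 bridged lactone C1 alcohol (C1 S, C3 methylidene)
Conditions: TBAF, AcOH, THF, 0 °C → rt
Reagents that add atoms: none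
Why: Fluoride-induced cleavage of the secondary silyl ether (desilylation), buffered with acetic acid so that the lactone is not opened, frees the C1 alcohol.

Step 14
Reactants: 20 bridged lactone C1 alcohol
Product: 22 enone lactone (C1 ketone, C2=C3 with methyl on C3, lactone unchanged), via methylidene ketone 21 (not isolated)
Conditions: DMP (1,1,1-triacetoxy-1,2-benziodoxol-3(1H)-one), NaHCO3, CH2Cl2, rt; then DBU (cat.), rt
Reagents that add atoms: none
Why: Oxidation with the periodinane gives the β,γ-unsaturated C1 ketone, and DBU then moves the exocyclic double bond into conjugation through the C2 dienolate (base-catalysed alkene isomerisation), which should go to completion because the trisubstituted conjugated C2=C3 enone is the thermodynamic isomer.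

Step 15
Reactants: 22 enone lactone
Product: 23 triol (C1 allylic alcohol, mainly the epimer with OH on the side of the C10 bridge; C7 primary alcohol on the exo CMe2 arm of C5; C9 (S) secondary alcohol on the exo arm of C10)
Conditions: LiAlH4, THF, 0 °C → rt; NaOH/H2O work-up
Reagents that add atoms: none
Why: Hydride reduction with LiAlH4 opens the lactone to the C7 primary and C9 secondary alcohols and reduces the enone by 1,2-addition from the face away from the C10 methyl, the C1 and C9 carbinol configurations being of no consequence because both are oxidised in the next step.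

Step 16
Reactants: 23 triol
Product: 24 2-[6-acetyl-4,6-dimethyl-2-oxobicyclo[3.1.1]hept-3-en-7-yl]-2-methylpropanal (target numbering: C1 enone; C10 methyl endo and acetyl C9/C8 exo; C5–H endo and C(CH3)2CHO arm C6/C7 exo)
Conditions: (COCl)2, DMSO, CH2Cl2, −78 °C; Et3N, −78 → −20 °C
Reagents that add atoms: none
Why: Swern oxidation converts all three hydroxyls into alkoxysulfonium salts before the base is added, so that C1, C7 and C9 are oxidised together and no C7 lactol can form and be over-oxidised back to the lactone.

Step 17
Reactants: 24 enone keto aldehyde; 25 3-methylbutanal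
Product: 27 (4R,5S,7R,9R,10R,11R)-9-hydroxy-7-(3-methylbutanoyloxy)longipin-2-en-1-one, via lanthanum aldolate 26 (not isolated)
Conditions: LaLi3(binaphthoxide)3 [LaLi3(C20H12O2)3, 20 mol%, the enantiomer that gives the (7R) product], LiOTf (20 mol%), THF, 0 °C; then 3-methylbutanal by syringe pump, 0 °C → rt
Reagents that add atoms: none
Why: Proposed new method: the lanthanum binaphthoxide deprotonates C8 of the methyl ketone (the only α-carbon that can enolise, since C6 and C10 are quaternary, C4 is a bridgehead and the vinylogous C3 methyl is less acidic and cannot reach C7), and the enolate adds to the non-enolisable C7 aldehyde in a 7-(enolendo)-exo-trig aldol that closes the seven-membered ring across the two exo arms held cofacial on C5 and C10. The metal aldolate then adds to 3-methylbutanal, and the hemiacetal delivers hydride to C9 through a six-membered chair transition state in which the metal bridges the hemiacetal oxygen and O9, so that hydrogen enters C9 on the face of O7, O9 ends trans to O7 and the acyl group stays on O7. The closest known reactions are the Evans–Tishchenko reduction of β-hydroxy ketones and the lanthanide-binaphthoxide-catalysed intermolecular aldol–Tishchenko reaction, in which the aldol is reversible and hydride transfer decides the stereochemistry; new here are the ring-closing aldol and the use of a second aldehyde as hydride donor. C9 is controlled by C7 through the cyclic hydride transfer, whereas C7 has no substrate bias, because the two faces of the new ring differ only in the distant C1 carbonyl and C3 methyl, so the two aldolates behave as quasi-enantiomers between which the chiral binaphthoxide must choose while retro-aldol keeps them in equilibrium. The step needs selectivity at C7 (catalyst), intramolecular over intermolecular aldol (secured by the proximity of the arms and by adding the aldehyde slowly after cyclisation) and a single enolisation site (secured by the quaternary carbons), and acyl migration is blocked by the trans relation of O7 and O9 on the rigid ring.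

Step 18
Reactants: 27 7-isovalerate 9-alcohol; 28 3-methylbut-2-enoyl chloride
Product: 29 (4R,5S,7R,9R,10R,11R)-7-(3-methylbutanoyloxy)-9-(3-methylbut-2-enoyloxy)longipin-2-en-1-one (CNP0335239.1)
Conditions: pyridine, DMAP (cat.), CH2Cl2, 0 °C → rt
Reagents that add atoms: none
Why: Acylation with the acid chloride under nucleophilic catalysis (esterification) should esterify the C9 hydroxyl, pyridine being preferred to a trialkylamine to avoid vinylketene formation and deconjugation of the senecioyl group.

**Compound list**

1 | (S)-but-3-yn-2-ol | C[C@H](O)C#C | starting material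
2 | (S)-1-[(but-3-yn-2-yloxy)methyl]-4-methoxybenzene | C[C@H](OCc1ccc(OC)cc1)C#C | intermediate
3 | [(1E,3S)-3-[(4-methoxybenzyl)oxy]-2-methylbut-1-en-1-yl]dimethylalane | C[C@H](OCc1ccc(OC)cc1)/C(C)=C/[Al](C)C | intermediate
4 | (2E,4S)-4-[(4-methoxybenzyl)oxy]-3-methylpent-2-en-1-ol | C[C@H](OCc1ccc(OC)cc1)/C(C)=C/CO | intermediate
5 | (2E,4S)-4-[(4-methoxybenzyl)oxy]-3-methylpent-2-enal | C[C@H](OCc1ccc(OC)cc1)/C(C)=C/C=O | intermediate
6 | methyl 3-methylbut-2-enoate | COC(=O)C=C(C)C | starting material
7 | (Z)-tert-butyl[(1-methoxy-3-methylbuta-1,3-dien-1-yl)oxy]dimethylsilane | C=C(C)/C=C(/OC)O[Si](C)(C)C(C)(C)C | intermediate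
8 | methyl (2E,5S,6E,8S)-5-hydroxy-8-[(4-methoxybenzyl)oxy]-3,7-dimethylnona-2,6-dienoate | COC(=O)/C=C(\C)C[C@H](O)/C=C(\C)[C@H](C)OCc1ccc(OC)cc1 | intermediate
9 | methyl (2E,5S,6E,8S)-5-[(tert-butyldimethylsilyl)oxy]-8-[(4-methoxybenzyl)oxy]-3,7-dimethylnona-2,6-dienoate | COC(=O)/C=C(\C)C[C@H](O[Si](C)(C)C(C)(C)C)/C=C(\C)[C@H](C)OCc1ccc(OC)cc1 | intermediate
10 | (2E,5S,6E,8S)-5-[(tert-butyldimethylsilyl)oxy]-8-[(4-methoxybenzyl)oxy]-3,7-dimethylnona-2,6-dienoic acid | OC(=O)/C=C(\C)C[C@H](O[Si](C)(C)C(C)(C)C)/C=C(\C)[C@H](C)OCc1ccc(OC)cc1 | intermediate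
11 | (2E,5S,6E,8S)-5-[(tert-butyldimethylsilyl)oxy]-8-[(4-methoxybenzyl)oxy]-3,7-dimethylnona-2,6-dienoyl chloride | ClC(=O)/C=C(\C)C[C@H](O[Si](C)(C)C(C)(C)C)/C=C(\C)[C@H](C)OCc1ccc(OC)cc1 | intermediate
12 | (5S,6E,8S)-5-[(tert-butyldimethylsilyl)oxy]-8-[(4-methoxybenzyl)oxy]-7-methyl-3-methylidenenona-1,6-dien-1-one (vinylketene) | O=C=CC(=C)C[C@H](O[Si](C)(C)C(C)(C)C)/C=C(\C)[C@H](C)OCc1ccc(OC)cc1 | intermediate
13 | (4S)-4-[(tert-butyldimethylsilyl)oxy]-7-[(1S)-1-[(4-methoxybenzyl)oxy]ethyl]-7-methyl-2-methylidenebicyclo[3.1.1]heptan-6-one (C10 methyl endo, C9 arm exo, OTBS on the C5-bridge side) | C[C@H](OCc1ccc(OC)cc1)[C@]1(C)[C@H]2C(=C)C[C@H](O[Si](C)(C)C(C)(C)C)[C@@H]1C2=O | intermediate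
14 | (4S)-4-[(tert-butyldimethylsilyl)oxy]-7-[(1S)-1-hydroxyethyl]-7-methyl-2-methylidenebicyclo[3.1.1]heptan-6-one (ring stereochemistry as in 13) | C[C@H](O)[C@]1(C)[C@H]2C(=C)C[C@H](O[Si](C)(C)C(C)(C)C)[C@@H]1C2=O | intermediate
15 | 2-methylpropanoyl chloride | CC(C)C(=O)Cl | starting material
16 | (1S)-1-[(4S)-4-[(tert-butyldimethylsilyl)oxy]-7-methyl-2-methylidene-6-oxobicyclo[3.1.1]heptan-7-yl]ethyl 2-methylpropanoate (ring stereochemistry as in 13) | C[C@H](OC(=O)C(C)C)[C@]1(C)[C@H]2C(=C)C[C@H](O[Si](C)(C)C(C)(C)C)[C@@H]1C2=O | intermediate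
17 | lithium C5 alkoxide of the bridged lactone (C6 exo, O5 endo; C1 OTBS; C3 methylidene) | C[C@@H]1OC(=O)C(C)(C)[C@]2(O[Li])[C@H]3[C@@H](O[Si](C)(C)C(C)(C)C)CC(=C)[C@@H]2[C@]31C | intermediate
18 | bridged lactone with C5 endo methyl oxalate (C6–C7(=O)–O9 lactone across exo-C5/exo-C10; C9 S; C1 OTBS; C3 methylidene) | C[C@@H]1OC(=O)C(C)(C)[C@]2(OC(=O)C(=O)OC)[C@H]3[C@@H](O[Si](C)(C)C(C)(C)C)CC(=C)[C@@H]2[C@]31C | intermediate
19 | C5-deoxy bridged lactone (C5–H endo; C1 OTBS; C3 methylidene) | C[C@@H]1OC(=O)C(C)(C)[C@@H]2[C@H]3[C@@H](O[Si](C)(C)C(C)(C)C)CC(=C)[C@@H]2[C@]31C | intermediate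
20 | bridged lactone C1 alcohol (C1 S; C3 methylidene) | C[C@@H]1OC(=O)C(C)(C)[C@@H]2[C@H]3[C@@H](O)CC(=C)[C@@H]2[C@]31C | intermediate
21 | bridged lactone C1 ketone with C3 methylidene | C[C@@H]1OC(=O)C(C)(C)[C@@H]2[C@H]3C(=O)CC(=C)[C@@H]2[C@]31C | intermediate
22 | enone lactone (C1 ketone, C2=C3, methyl on C3; lactone across C5/C10) | C[C@@H]1OC(=O)C(C)(C)[C@@H]2[C@H]3C(=O)C=C(C)[C@@H]2[C@]31C | intermediate
23 | triol: C1 allylic alcohol (OH on the C10-bridge side), C7 primary alcohol, C9 (S) secondary alcohol | C[C@H](O)[C@]1(C)[C@H]2C(C)=C[C@@H](O)[C@@H]1[C@H]2C(C)(C)CO | intermediate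
24 | 2-[6-acetyl-4,6-dimethyl-2-oxobicyclo[3.1.1]hept-3-en-7-yl]-2-methylpropanal (acetyl and CMe2CHO arms exo, C10 methyl and C5–H endo) | CC(=O)[C@]1(C)[C@H]2C(C)=CC(=O)[C@@H]1[C@H]2C(C)(C)C=O | intermediate
25 | 3-methylbutanal | CC(C)CC=O | starting material
26 | C7 aldolate of (7R)-7-hydroxylongipin-2-ene-1,9-dione, bound to the lanthanum–lithium catalyst (drawn as the lithium alkoxide) | O=C1C[C@@H](O[Li])C(C)(C)[C@@H]2[C@H]3C(=O)C=C(C)[C@@H]2[C@]31C | intermediate
27 | (4R,5S,7R,9R,10R,11R)-9-hydroxy-7-(3-methylbutanoyloxy)longipin-2-en-1-one | O[C@@H]1C[C@@H](OC(=O)CC(C)C)C(C)(C)[C@@H]2[C@H]3C(=O)C=C(C)[C@@H]2[C@]31C | intermediate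
28 | 3-methylbut-2-enoyl chloride | CC(C)=CC(=O)Cl | starting material
29 | (4R,5S,7R,9R,10R,11R)-7-(3-methylbutanoyloxy)-9-(3-methylbut-2-enoyloxy)longipin-2-en-1-one (CNP0335239.1) | CC(C)=CC(=O)O[C@@H]1C[C@@H](OC(=O)CC(C)C)C(C)(C)[C@@H]2[C@H]3C(=O)C=C(C)[C@@H]2[C@]31C | target

**Step count and risks**

Total step count: 18. Longest linear sequence: 17 steps (from 1 through steps 1–3 and 5–18); step 4 is a one-step side branch.

Steps most likely to fail:

Step 17. The chiral lanthanide may discriminate poorly between the two interconverting C7 aldolates, 3-methylbutanal may be consumed by its own aldol–Tishchenko chain faster than it reduces C9, or the aldol may dehydrate. The fallback is stepwise and uses known chemistry; it sets out from 24. Kinetic deprotonation with LDA in THF at −78 °C and intramolecular aldol addition should give (4R,5S,7R,10R,11R)-7-hydroxylongipin-2-ene-1,9-dione F1 together with its C7 epimer, (4R,5S,7S,10R,11R)-7-hydroxylongipin-2-ene-1,9-dione F2. The two are separated by chromatography, and F2 is re-equilibrated through retro-aldol and aldol with a substoichiometric amount of LiOt-Bu at low temperature and recycled. F1 is then reduced under Evans–Tishchenko conditions with 3-methylbutanal 25 and catalytic SmI2 in THF at −10 °C, which comes back to the route at 27.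

Step 8. The cycloaddition onto an alkene flanked by two allylic C–O bonds may be so slow that vinylketene oligomerisation prevails, or facial selectivity may erode if the C9 centre works against C1. The fallback sets out from acid 10 and replaces the ketene by a more electrophilic keteniminium ion. The vinylketene generated from 11 at 0 °C is intercepted with pyrrolidine to give the β,γ-unsaturated amide, 1-[(5S,6E,8S)-5-[(tert-butyldimethylsilyl)oxy]-8-[(4-methoxybenzyl)oxy]-7-methyl-3-methylidenenon-6-enoyl]pyrrolidine F3. Tf2O and 2,4,6-collidine in 1,2-dichloroethane convert it into the vinylketeniminium triflate F4, whose intramolecular [2+2] cycloaddition should give the cyclobutaniminium triflate F5. Hydrolysis with aqueous NaHCO3 comes back to the route at 13.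

Step 11. The amide base may attack the strained ketone, the lithium aldolate may revert by retro-aldol before it is acylated, or acylation of the hindered tertiary alkoxide may be incomplete. The fallback sets out from alcohol 14 and forms the enolate reductively instead of by deprotonation. Acylation with 2-bromo-2-methylpropanoyl bromide and pyridine should give the bromo ester, (1S)-1-[(4S)-4-[(tert-butyldimethylsilyl)oxy]-7-methyl-2-methylidene-6-oxobicyclo[3.1.1]heptan-7-yl]ethyl 2-bromo-2-methylpropanoate F6. SmI2 (2.2 equiv) in THF at −78 °C then effects an intramolecular Reformatsky reaction through a samarium enolate chelated to the ketone, giving the tertiary hydroxy lactone (C5 endo OH, otherwise as 18) F7. Methyl chlorooxalate with DMAP and pyridine converts F7 into the oxalate, which comes back to the route at 18.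

Further compounds
F1 | step 17 | (4R,5S,7R,10R,11R)-7-hydroxylongipin-2-ene-1,9-dione | O=C1C[C@@H](O)C(C)(C)[C@@H]2[C@H]3C(=O)C=C(C)[C@@H]2[C@]31C
F2 | step 17 | (4R,5S,7S,10R,11R)-7-hydroxylongipin-2-ene-1,9-dione | O=C1C[C@H](O)C(C)(C)[C@@H]2[C@H]3C(=O)C=C(C)[C@@H]2[C@]31C
F3 | step 8 | 1-[(5S,6E,8S)-5-[(tert-butyldimethylsilyl)oxy]-8-[(4-methoxybenzyl)oxy]-7-methyl-3-methylidenenon-6-enoyl]pyrrolidine | O=C(CC(=C)C[C@H](O[Si](C)(C)C(C)(C)C)/C=C(\C)[C@H](C)OCc1ccc(OC)cc1)N1CCCC1
F4 | step 8 | vinylketeniminium triflate derived from F3 | C=C(C=C=[N+]1CCCC1)C[C@H](O[Si](C)(C)C(C)(C)C)/C=C(\C)[C@H](C)OCc1ccc(OC)cc1.[O-]S(=O)(=O)C(F)(F)F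
F5 | step 8 | pyrrolidinium-ylidene (cyclobutaniminium) triflate corresponding to ketone 13 | C[C@H](OCc1ccc(OC)cc1)[C@]1(C)[C@H]2C(=C)C[C@H](O[Si](C)(C)C(C)(C)C)[C@@H]1C2=[N+]1CCCC1.[O-]S(=O)(=O)C(F)(F)F
F6 | step 11 | (1S)-1-[(4S)-4-[(tert-butyldimethylsilyl)oxy]-7-methyl-2-methylidene-6-oxobicyclo[3.1.1]heptan-7-yl]ethyl 2-bromo-2-methylpropanoate | C[C@H](OC(=O)C(C)(C)Br)[C@]1(C)[C@H]2C(=C)C[C@H](O[Si](C)(C)C(C)(C)C)[C@@H]1C2=O
F7 | step 11 | bridged lactone with C5 endo tertiary alcohol (C1 OTBS, C3 methylidene) | C[C@@H]1OC(=O)C(C)(C)[C@]2(O)[C@H]3[C@@H](O[Si](C)(C)C(C)(C)C)CC(=C)[C@@H]2[C@]31C
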